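**One-step world.** In a one-step world, L + D ⇌ X, an equal charge of L and D loses the same amount of each. This flask also holds G, which can take D away.

- theta: L 32 mM; D 32 mM; G 160 mM; the very flask that is asked about, followed so far
- flask: L 32 mM; D 32.0 mM; G 160 mM; time 40 h

theta run (percent of the L charged): time / h: X / % = 3.00: 19.9; 4.00: 22.4; 6.00: 26.2; 10.0: 27.5; 15.0: 27.7

(readings scatter by 0.3 percentage points)

- the numbers in the tables scatter with a standard deviation of 0.3 percentage points
- what may be going on: L + D <-> X; G + D -> Z; 2 G -> J

- when, up to 40 h, the flask holds most X
- the amount of X, in percent of the L charged, at that time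
- earliest time at which at least nineteen twentieths of that best amount are there
- latest time at which they still are

**The puzzle.** You read X at 27.5% after 10.0 h and 27.7% after 15.0 h. The early rise, from 3.00 h to 4.00 h, was faster than this one. Yet 72.3% of the L is still free. Why stall with substrate in hand?

**Bound over free.** Where X stands still, its making and its way back balance, so [X]/[L] = K[D], with K the equilibrium constant of the first step. Call this a quasi-equilibrium. Take the bound-to-free ratio, [X]/[L] on the plateau: you read 0.383. It tells you K[D]. The one-step ledger leaves at most 23.1 mM of D, so K is at least 16.6 L mol⁻¹. If G keeps taking D, the ratio must sink with [D]. So my own reckoning puts the top between 10.0 h and 15.0 h, near 27.7%, with a slow decline after it.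

**The forecast.** The forecast gave 27.8% at 16 h, from 6.2 h to 37 h, holding that “the stall must come from loss of D, not L”.

**The result.** The flask gives 28.2% at 11.3 h, and the asked window runs from 6.76 h to 20.9 h.

    L + D ⇌ X (K = 30.0 L mol⁻¹, k = 0.00100 L mol⁻¹ s⁻¹)
    G + D → Z (k = 1.70 × 10⁻⁴ L mol⁻¹ s⁻¹)
    2 G → J (k = 2.30 × 10⁻⁴ L mol⁻¹ s⁻¹)

**Second flask.** At that top the flask still has 40.8% of its D free, which is 13.1 mM. Your plateau ratio 0.383 over this [D] reads K as 29.3 L mol⁻¹. Now take the neighbour charged with 130 mM of D. After 40.0 h it has 43.6% of its D free, so the ratio should be 1.66, which puts X at 62.4%. That neighbour holds 63.2% X.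

(The readings are simulated for substances that don't exist; the scatter is artificial.)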